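**Retrosynthetic overview**

1. The plan rests on one feature of the isoflavan (ring C = O1, C2, C3, C4; ring A fused; ring B on C3): the ortho oxygen O2' of ring B can reach benzylic C4. Tying O2' to C4 makes the C3–C4 bond a ring bond of a 2-aryl-2,3-dihydrobenzofuran, the furan ring of a cis-pterocarpan.
2. Target ⇐ reductive cleavage of the benzylic C4–O2' bond of a (6aR,11aR)-pterocarpan diol. Its two 1,1-dimethylallyl groups (C6 and C5') ⇐ double aromatic Claisen rearrangement of the O7 and O4' prenyl ethers.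
3. Pterocarpan ⇐ O1–C2 bond (pyran ring C) by Mitsunobu closure of the ring A phenol onto the primary alcohol from the cis dihydrobenzofuran ester.
4. cis ester ⇐ C3–C4 bond by enantioselective rhodium carbenoid insertion of the ring B aryldiazoacetate into the benzylic C–H of its O2'–CH2–ring A ether. Diazo ester ⇐ diazo transfer, Mitsunobu etherification, and prenylation/silylation of 2,4-dihydroxybenzaldehyde and methyl 2,4-dihydroxyphenylacetate.
5. Ring order: rings A and B are bought; the temporary furan ring is closed first (key step), pyran ring C second, and the furan ring is opened last.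

Key step: step 7

Assumption: by analogy with simpler 2-aryl cases, Rh2(S-PTTL)4 (dirhodium tetrakis[N-phthaloyl-(S)-tert-leucinate]) is taken to give the (2R,3S) cis ester of the key step. If a first run shows the opposite sense, Rh2(R-PTTL)4 is used and nothing else changes.

**Route**

Step 1
Reactants: 1 2,4-dihydroxybenzaldehyde; 2 1-bromo-3-methylbut-2-ene (prenyl bromide)
Product: 3 2-hydroxy-4-[(3-methylbut-2-en-1-yl)oxy]benzaldehyde
Conditions: K2CO3 (1.0 equiv), acetone, 50 °C
Reagents that add atoms: none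
Why: Williamson etherification in which the 2-OH, tied up in a hydrogen bond to the aldehyde carbonyl, is the poorer nucleophile, so that the allylic bromide should alkylate O4 alone.

Step 2
Reactants: 3 2-hydroxy-4-[(3-methylbut-2-en-1-yl)oxy]benzaldehyde
Product: 4 2-[(tert-butyldimethylsilyl)oxy]-4-[(3-methylbut-2-en-1-yl)oxy]benzaldehyde
Conditions: TBSCl, imidazole, DMF, rt
Reagents that add atoms: tert-butyldimethylsilyl chloride (TBSCl), CC(C)(C)[Si](C)(C)Cl
Why: Standard silylation of the remaining phenol with a silyl chloride and imidazole, giving a group that is inert to a rhodium carbenoid and comes off later with fluoride.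

Step 3
Reactants: 4 2-[(tert-butyldimethylsilyl)oxy]-4-[(3-methylbut-2-en-1-yl)oxy]benzaldehyde
Product: 5 {2-[(tert-butyldimethylsilyl)oxy]-4-[(3-methylbut-2-en-1-yl)oxy]phenyl}methanol
Conditions: NaBH4, MeOH/THF, 0 °C, 15 min; NH4Cl
Reagents that add atoms: none
Why: Borohydride reduction of the aryl aldehyde to the benzylic alcohol, kept short and cold and quenched with NH4Cl so that the silyl group does not shift from the phenol oxygen to the new alkoxide.

Step 4
Reactants: 6 methyl 2-(2,4-dihydroxyphenyl)acetate; 2 1-bromo-3-methylbut-2-ene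
Product: 7 methyl 2-{2-hydroxy-4-[(3-methylbut-2-en-1-yl)oxy]phenyl}acetate
Conditions: K2CO3 (1.0 equiv), 2 (0.95 equiv), acetone, rt
Reagents that add atoms: none
Why: Williamson etherification with the bromide as limiting reagent, which should favour the open 4-OH over the 2-OH that is flanked by the CH2CO2Me arm and hydrogen-bonded to its carbonyl; any 2-O and bis ethers are removed by chromatography.

Step 5
Reactants: 7 methyl 2-{2-hydroxy-4-[(3-methylbut-2-en-1-yl)oxy]phenyl}acetate; 5 {2-[(tert-butyldimethylsilyl)oxy]-4-[(3-methylbut-2-en-1-yl)oxy]phenyl}methanol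
Product: 8 methyl 2-[2-({2-[(tert-butyldimethylsilyl)oxy]-4-[(3-methylbut-2-en-1-yl)oxy]benzyl}oxy)-4-[(3-methylbut-2-en-1-yl)oxy]phenyl]acetate
Conditions: PPh3, DIAD, THF, 0 °C → rt
Reagents that add atoms: none
Why: Mitsunobu etherification of the one free phenol (O2') with the primary benzylic alcohol, which forms the O2'–CH2 ether without passing through the unstable 2,4-dioxygenated benzyl halide and leaves the silyl and prenyl ethers alone.

Step 6
Reactants: 8 methyl 2-[2-({2-[(tert-butyldimethylsilyl)oxy]-4-[(3-methylbut-2-en-1-yl)oxy]benzyl}oxy)-4-[(3-methylbut-2-en-1-yl)oxy]phenyl]acetate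
Product: 9 methyl 2-diazo-2-[2-({2-[(tert-butyldimethylsilyl)oxy]-4-[(3-methylbut-2-en-1-yl)oxy]benzyl}oxy)-4-[(3-methylbut-2-en-1-yl)oxy]phenyl]acetate
Conditions: p-ABSA, DBU, MeCN, 0 °C → rt
Reagents that add atoms: 4-acetamidobenzenesulfonyl azide (p-ABSA), CC(=O)Nc1ccc(cc1)S(=O)(=O)N=[N+]=[N-]
Why: Regitz diazo transfer from the sulfonyl azide to the DBU-generated arylacetate enolate, the standard entry to aryldiazoacetates, under which aryl silyl ethers and allyl ethers are stable.

Step 7
Reactants: 9 methyl 2-diazo-2-[2-({2-[(tert-butyldimethylsilyl)oxy]-4-[(3-methylbut-2-en-1-yl)oxy]benzyl}oxy)-4-[(3-methylbut-2-en-1-yl)oxy]phenyl]acetate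
Product: 10 methyl (2R,3S)-2-{2-[(tert-butyldimethylsilyl)oxy]-4-[(3-methylbut-2-en-1-yl)oxy]phenyl}-6-[(3-methylbut-2-en-1-yl)oxy]-2,3-dihydro-1-benzofuran-3-carboxylate (cis)
Conditions: Rh2(S-PTTL)4 (2 mol %), toluene (0.02 M), slow addition of 9, −78 → −40 °C
Reagents that add atoms: none
Why: The dirhodium carboxylate expels N2 from 9, and the donor/acceptor rhodium carbenoid at C3 inserts, through a three-centre transition state with hydride-transfer character, into a benzylic C–H of the O2'–CH2–ring A ether. The closest known reaction type is the enantioselective intramolecular C–H insertion of methyl 2-(benzyloxy)aryl diazoacetates with phthalimido-amino-acid dirhodium carboxylates, which gives cis-2-aryl-2,3-dihydrobenzofuran-3-carboxylates. The furan ring is closed by 1,5-insertion (a five-membered ring through C3, C1', C2', O2' and C4), and this forms the C3–C4 bond. Both new stereocentres (C2 and C3 of the dihydrobenzofuran) are set together by the chiral carboxylate ligands, which choose the carbenoid face and one of the two enantiotopic benzylic hydrogens; the cis relation of aryl and ester is kinetic and is kept by working cold and without base. The step needs site selectivity for this C–H over the prenyl alkenes, their allylic C–H bonds and carbene dimerisation; the ether oxygen and the 2,4-dioxygenated ring A make it the most hydridic C–H within reach of a five-membered closure, the bulky carbenoid reacts poorly with trisubstituted alkenes, and slow addition at high dilution suppresses bimolecular paths.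

Step 8
Reactants: 10 methyl (2R,3S)-2-{2-[(tert-butyldimethylsilyl)oxy]-4-[(3-methylbut-2-en-1-yl)oxy]phenyl}-6-[(3-methylbut-2-en-1-yl)oxy]-2,3-dihydro-1-benzofuran-3-carboxylate
Product: 11 [(2R,3R)-2-{2-[(tert-butyldimethylsilyl)oxy]-4-[(3-methylbut-2-en-1-yl)oxy]phenyl}-6-[(3-methylbut-2-en-1-yl)oxy]-2,3-dihydro-1-benzofuran-3-yl]methanol
Conditions: LiAlH4, THF, −40 → 0 °C; Na2SO4·10H2O
Reagents that add atoms: none
Why: Hydride reduction of the ester to the primary alcohol, run cold and at once so that reduction outruns enolisation of the cis ester (which would epimerise C3 or open the furan ring by beta-elimination of the aryloxide), after which C3 is no longer acidic.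

Step 9
Reactants: 11 [(2R,3R)-2-{2-[(tert-butyldimethylsilyl)oxy]-4-[(3-methylbut-2-en-1-yl)oxy]phenyl}-6-[(3-methylbut-2-en-1-yl)oxy]-2,3-dihydro-1-benzofuran-3-yl]methanol
Product: 12 2-[(2R,3R)-3-(hydroxymethyl)-6-[(3-methylbut-2-en-1-yl)oxy]-2,3-dihydro-1-benzofuran-2-yl]-5-[(3-methylbut-2-en-1-yl)oxy]phenol
Conditions: TBAF, AcOH (1:1), THF, 0 °C
Reagents that add atoms: none
Why: Fluoride cleavage of the aryl silyl ether, buffered with acetic acid so that the freed ortho phenol stays protonated and the neighbouring benzylic aryl ether does not open to an ortho-quinone methide.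

Step 10
Reactants: 12 2-[(2R,3R)-3-(hydroxymethyl)-6-[(3-methylbut-2-en-1-yl)oxy]-2,3-dihydro-1-benzofuran-2-yl]-5-[(3-methylbut-2-en-1-yl)oxy]phenol
Product: 13 (6aR,11aR)-3,9-bis[(3-methylbut-2-en-1-yl)oxy]-6a,11a-dihydro-6H-[1]benzofuro[3,2-c]chromene (cis-pterocarpan)
Conditions: PPh3, DIAD, THF (0.01 M), 0 °C → rt
Reagents that add atoms: none
Why: Intramolecular Mitsunobu etherification in which the ring A phenol displaces the activated primary oxygen at C6 (6-exo-tet SN2), closing the pyran ring without touching either stereocentre; the cis arrangement of aryl group and CH2OH from step 7 gives the cis-fused pterocarpan.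

Step 11
Reactants: 13 (6aR,11aR)-3,9-bis[(3-methylbut-2-en-1-yl)oxy]-6a,11a-dihydro-6H-[1]benzofuro[3,2-c]chromene
Product: 14 (6aR,11aR)-2,8-bis(2-methylbut-3-en-2-yl)-6a,11a-dihydro-6H-[1]benzofuro[3,2-c]chromene-3,9-diol
Conditions: PhNEt2 (degassed), 190 °C, sealed tube, Ar
Reagents that add atoms: none
Why: Twofold aromatic Claisen rearrangement, each [3,3] shift delivering the dimethyl-substituted allyl terminus to the ortho carbon remote from the ring-fusion oxygen (C2 on ring A, C8 on ring D: para to the second oxygen and the only ortho sites that can take a quaternary carbon without crowding), with rearomatisation to the phenol and no change at C6a or C11a.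

Step 12
Reactants: 14 (6aR,11aR)-2,8-bis(2-methylbut-3-en-2-yl)-6a,11a-dihydro-6H-[1]benzofuro[3,2-c]chromene-3,9-diol
Product: 15 Manuifolin E, (3R)-3-[2,4-dihydroxy-5-(2-methylbut-3-en-2-yl)phenyl]-6-(2-methylbut-3-en-2-yl)-3,4-dihydro-2H-chromen-7-ol
Conditions: Li (excess), NH3(l)/THF, −78 → −33 °C; NH4Cl
Reagents that add atoms: none
Why: Dissolving-metal (Birch-type) cleavage of the one benzylic C–O bond, C11a–O11, which turns C11a into the C4 methylene and frees the 2'-OH; the phenols are carried as lithium phenoxides that shield both rings from reduction, the isolated vinyl groups are not reduced without an added alcohol, and C6a (C3 of the isoflavan) is not involved, so its R configuration is kept.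

**Compound list**

1 | 2,4-dihydroxybenzaldehyde | O=Cc1ccc(O)cc1O | starting material
2 | 1-bromo-3-methylbut-2-ene (prenyl bromide) | CC(C)=CCBr | starting material
3 | 2-hydroxy-4-[(3-methylbut-2-en-1-yl)oxy]benzaldehyde | O=Cc1ccc(OCC=C(C)C)cc1O | intermediate
4 | 2-[(tert-butyldimethylsilyl)oxy]-4-[(3-methylbut-2-en-1-yl)oxy]benzaldehyde | O=Cc1ccc(OCC=C(C)C)cc1O[Si](C)(C)C(C)(C)C | intermediate
5 | {2-[(tert-butyldimethylsilyl)oxy]-4-[(3-methylbut-2-en-1-yl)oxy]phenyl}methanol | OCc1ccc(OCC=C(C)C)cc1O[Si](C)(C)C(C)(C)C | intermediate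
6 | methyl 2-(2,4-dihydroxyphenyl)acetate | COC(=O)Cc1ccc(O)cc1O | starting material
7 | methyl 2-{2-hydroxy-4-[(3-methylbut-2-en-1-yl)oxy]phenyl}acetate | COC(=O)Cc1ccc(OCC=C(C)C)cc1O | intermediate
8 | methyl 2-[2-({2-[(tert-butyldimethylsilyl)oxy]-4-[(3-methylbut-2-en-1-yl)oxy]benzyl}oxy)-4-[(3-methylbut-2-en-1-yl)oxy]phenyl]acetate | COC(=O)Cc1ccc(OCC=C(C)C)cc1OCc1ccc(OCC=C(C)C)cc1O[Si](C)(C)C(C)(C)C | intermediate
9 | methyl 2-diazo-2-[2-({2-[(tert-butyldimethylsilyl)oxy]-4-[(3-methylbut-2-en-1-yl)oxy]benzyl}oxy)-4-[(3-methylbut-2-en-1-yl)oxy]phenyl]acetate | COC(=O)C(=[N+]=[N-])c1ccc(OCC=C(C)C)cc1OCc1ccc(OCC=C(C)C)cc1O[Si](C)(C)C(C)(C)C | intermediate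
10 | methyl (2R,3S)-2-{2-[(tert-butyldimethylsilyl)oxy]-4-[(3-methylbut-2-en-1-yl)oxy]phenyl}-6-[(3-methylbut-2-en-1-yl)oxy]-2,3-dihydro-1-benzofuran-3-carboxylate | COC(=O)[C@H]1c2ccc(OCC=C(C)C)cc2O[C@H]1c1ccc(OCC=C(C)C)cc1O[Si](C)(C)C(C)(C)C | intermediate
11 | [(2R,3R)-2-{2-[(tert-butyldimethylsilyl)oxy]-4-[(3-methylbut-2-en-1-yl)oxy]phenyl}-6-[(3-methylbut-2-en-1-yl)oxy]-2,3-dihydro-1-benzofuran-3-yl]methanol | OC[C@H]1c2ccc(OCC=C(C)C)cc2O[C@H]1c1ccc(OCC=C(C)C)cc1O[Si](C)(C)C(C)(C)C | intermediate
12 | 2-[(2R,3R)-3-(hydroxymethyl)-6-[(3-methylbut-2-en-1-yl)oxy]-2,3-dihydro-1-benzofuran-2-yl]-5-[(3-methylbut-2-en-1-yl)oxy]phenol | OC[C@H]1c2ccc(OCC=C(C)C)cc2O[C@H]1c1ccc(OCC=C(C)C)cc1O | intermediate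
13 | (6aR,11aR)-3,9-bis[(3-methylbut-2-en-1-yl)oxy]-6a,11a-dihydro-6H-[1]benzofuro[3,2-c]chromene | C3[C@H]1c2ccc(OCC=C(C)C)cc2O[C@H]1c1ccc(OCC=C(C)C)cc1O3 | intermediate
14 | (6aR,11aR)-2,8-bis(2-methylbut-3-en-2-yl)-6a,11a-dihydro-6H-[1]benzofuro[3,2-c]chromene-3,9-diol | C3[C@H]1c2cc(C(C)(C)C=C)c(O)cc2O[C@H]1c1cc(C(C)(C)C=C)c(O)cc1O3 | intermediate
15 | Manuifolin E, (3R)-3-[2,4-dihydroxy-5-(2-methylbut-3-en-2-yl)phenyl]-6-(2-methylbut-3-en-2-yl)-3,4-dihydro-2H-chromen-7-ol | C=CC(C)(C)c1cc2c(cc1O)OC[C@@H](c1cc(C(C)(C)C=C)c(O)cc1O)C2 | target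

**Step count and risks**

Total step count: 12. Longest linear sequence: 11 steps (steps 1–3 and 5–12, from 2,4-dihydroxybenzaldehyde).

Steps most likely to fail:

Step 7. The ortho silyloxy group on ring A lies outside the simple 2-aryl cases on which this catalyst family is proven, so discrimination between the carbenoid faces and the two benzylic hydrogens may be incomplete and the enantiomeric purity too low. Fallback: stereochemical purity is secured on the substrate, not by the catalyst. The fallback sets out from alcohol 11 of incomplete enantiopurity. Acylation with (1S)-camphanoyl chloride (Et3N, DMAP, CH2Cl2) gives [(2R,3R)-2-{2-[(tert-butyldimethylsilyl)oxy]-4-[(3-methylbut-2-en-1-yl)oxy]phenyl}-6-[(3-methylbut-2-en-1-yl)oxy]-2,3-dihydro-1-benzofuran-3-yl]methyl (1S,4R)-camphanate F1, accompanied by the camphanate of the (2S,3S) alcohol F2. F1 is freed from F2 by crystallisation or chromatography. Methanolysis (K2CO3, MeOH, 0 °C → rt) removes the camphanoyl group and the aryl silyl group together, and the route is rejoined at 12.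

Step 11. At 190 °C the phenols, once formed, may react further: abnormal Claisen shift of the new side chain, ring closure of the phenol onto the vinyl group, loss of isoprene, or opening of the 3-hydroxypterocarpan through a quinone methide. Rearrangement to the more crowded ortho positions is the second concern. Fallback: the rearrangement is coupled to acylation so that no free phenol accumulates. Setting out from 13, heating in PhNEt2 with butanoic anhydride (185 °C) should give (6aR,11aR)-2,8-bis(2-methylbut-3-en-2-yl)-6a,11a-dihydro-6H-[1]benzofuro[3,2-c]chromene-3,9-diyl dibutanoate F3. Methanolysis (K2CO3, MeOH, rt) returns to the route at 14.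

Step 12. Electron transfer into two phenoxide-bearing rings may be too slow for clean C–O scission. Alternatively the para phenoxide may open the ring to a quinone methide that tautomerises to the isoflav-3-ene, with loss of the C3 configuration. Fallback: the phenols are masked so that the arene accepts an electron and cannot form a quinone methide. Setting out from 14, silylation (TBSOTf, 2,6-lutidine, CH2Cl2, 0 °C) gives (6aR,11aR)-3,9-bis[(tert-butyldimethylsilyl)oxy]-2,8-bis(2-methylbut-3-en-2-yl)-6a,11a-dihydro-6H-[1]benzofuro[3,2-c]chromene F4. Cleavage with lithium 4,4'-di-tert-butylbiphenylide (LiDBB, THF, −78 °C; NH4Cl) should give 2-[(3R)-7-[(tert-butyldimethylsilyl)oxy]-6-(2-methylbut-3-en-2-yl)-3,4-dihydro-2H-chromen-3-yl]-5-[(tert-butyldimethylsilyl)oxy]-4-(2-methylbut-3-en-2-yl)phenol F5. Desilylation (TBAF, AcOH, THF, 0 °C) arrives at 15.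

**Further compounds**

F1 | step 7 | [(2R,3R)-2-{2-[(tert-butyldimethylsilyl)oxy]-4-[(3-methylbut-2-en-1-yl)oxy]phenyl}-6-[(3-methylbut-2-en-1-yl)oxy]-2,3-dihydro-1-benzofuran-3-yl]methyl (1S,4R)-4,7,7-trimethyl-3-oxo-2-oxabicyclo[2.2.1]heptane-1-carboxylate | O=C(OC[C@H]1c2ccc(OCC=C(C)C)cc2O[C@H]1c1ccc(OCC=C(C)C)cc1O[Si](C)(C)C(C)(C)C)[C@@]12CC[C@@](C)(C(=O)O1)C2(C)C
F2 | step 7 | [(2S,3S)-2-{2-[(tert-butyldimethylsilyl)oxy]-4-[(3-methylbut-2-en-1-yl)oxy]phenyl}-6-[(3-methylbut-2-en-1-yl)oxy]-2,3-dihydro-1-benzofuran-3-yl]methyl (1S,4R)-4,7,7-trimethyl-3-oxo-2-oxabicyclo[2.2.1]heptane-1-carboxylate | O=C(OC[C@@H]1c2ccc(OCC=C(C)C)cc2O[C@@H]1c1ccc(OCC=C(C)C)cc1O[Si](C)(C)C(C)(C)C)[C@@]12CC[C@@](C)(C(=O)O1)C2(C)C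
F3 | step 11 | (6aR,11aR)-2,8-bis(2-methylbut-3-en-2-yl)-6a,11a-dihydro-6H-[1]benzofuro[3,2-c]chromene-3,9-diyl dibutanoate | C3[C@H]1c2cc(C(C)(C)C=C)c(OC(=O)CCC)cc2O[C@H]1c1cc(C(C)(C)C=C)c(OC(=O)CCC)cc1O3
F4 | step 12 | (6aR,11aR)-3,9-bis[(tert-butyldimethylsilyl)oxy]-2,8-bis(2-methylbut-3-en-2-yl)-6a,11a-dihydro-6H-[1]benzofuro[3,2-c]chromene | C3[C@H]1c2cc(C(C)(C)C=C)c(O[Si](C)(C)C(C)(C)C)cc2O[C@H]1c1cc(C(C)(C)C=C)c(O[Si](C)(C)C(C)(C)C)cc1O3
F5 | step 12 | 2-[(3R)-7-[(tert-butyldimethylsilyl)oxy]-6-(2-methylbut-3-en-2-yl)-3,4-dihydro-2H-chromen-3-yl]-5-[(tert-butyldimethylsilyl)oxy]-4-(2-methylbut-3-en-2-yl)phenol | C3[C@@H](c2cc(C(C)(C)C=C)c(O[Si](C)(C)C(C)(C)C)cc2O)Cc1cc(C(C)(C)C=C)c(O[Si](C)(C)C(C)(C)C)cc1O3
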